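The readings come from a simulation on assumed constants; the scatter is artificial.

I decided to count turnovers first, because someone repeating these flasks needs to know how far each catalyst has got at every sampling.

common to all: catalyst 0.00120 M
- east: substrate 0.120 M; reagent 0.120 M
- north: substrate 0.0600 M; reagent 0.0600 M
- north-west: substrate 0.0600 M; reagent 0.120 M
- south-west: substrate 0.120 M; reagent 0.360 M
- west: substrate 0.120 M; reagent 0.120 M; time 76 min

- east run (time / min: [target] / M): 0.76: 0.0101; 1.2: 0.0169; 1.9: 0.0259; 3.0: 0.0310; 4.8: 0.0449; 7.6: 0.0582; 12: 0.0782; 19: 0.0854
- north run (time / min: [target] / M): 0.76: 0.0049; 1.2: 0.0045; 1.9: 0.0061; 3.0: 0.0064; 4.8: 0.0156; 7.6: 0.0186; 12: 0.0282; 19: 0.0344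
- north-west run (time / min: [target] / M): 0.76: 0.0049; 1.2: 0.0077; 1.9: 0.0158; 3.0: 0.0158; 4.8: 0.0261; 7.6: 0.0302; 12: 0.0423; 19: 0.0532
- south-west run (time / min: [target] / M): 0.76: 0.0231; 1.2: 0.0284; 1.9: 0.0437; 3.0: 0.0635; 4.8: 0.0807; 7.6: 0.1005; 12: 0.1120; 19: 0.1173

(each reading ± 0.002 M)

- Overall: substrate + reagent -> target, with catalyst as catalyst.
- Constant volume, constant temperature.
- What is held in complexes is read along with the free species.
- "The second partner" is reagent.
- An order is taken over about fifteen percent of the charge, up and down.

* reaction order in [substrate] at the outset, round the charge of the east run, defined at two percent of the substrate turned into target (one fixed amount of target, the same in the runs compared)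
* reaction order in [reagent] at the outset, round the charge of the east run, defined at two percent of the substrate turned into target
* the north run starts with 0.0600 M less of substrate and of reagent than the east run, and with no target. Compared where both hold the same amount of substrate, once fifteen percent of what the north run was charged with has turned into target, is the north run faster, slower or alike (within a tenth)?
* target in the west run at 76 min, as a share of the substrate charged

In the east run, 0.120 M of substrate stands on 0.00120 M of catalyst, so full conversion asks 100 turnovers of each catalyst. The rule of thumb I used says that the rate follows substrate times reagent. With equal charges, the share turned is then time over time plus a constant, which I read from the last east reading: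

19 min × (0.120 M − 0.0854 M) / 0.0854 M = 7.70 min

I called this reading the turnover clock, the minutes in which half of the turnovers are done at equal charges of that size (the second-order half-life). The west run repeats the east charge, so I reckoned its share as:

76 min / (76 min + 7.70 min) = 90.8%

The rule also answered the comparison of north and east. The two charges differ by 0.0600 M in both substrate and reagent, so at equal substrate they hold equal reagent, and I expected them to be alike.

The border appeared in the south-west run, where reagent stands at 3.00 times the substrate. I integrated the same rule for unequal charges at 7.6 min, using the fractions of reagent and substrate left:

ln[(0.259 M / 0.360 M) / (0.0195 M / 0.120 M)] = 1.49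

(0.360 M − 0.120 M) × 7.6 min / (0.120 M × 1.49) = 10.2 min

That clock ran longer than the east one, so 3.00 times the reagent earned a speed-up of 2.26. This put my order in reagent, taken across that span of reagent charges, at 0.744, and I kept the rule's 1 for substrate.

The forecast gave 1 in substrate, 0.75 in reagent, alike for the comparison and 91% for the west run, holding that “excess reagent is holding the catalyst back”.

The flask gave 0.83 in substrate, 0.83 in reagent, alike for the comparison at a rate ratio of 1.0, and 92.5% for the west run.

    catalyst + substrate + reagent → target + catalyst (1296 /M²/min)
    substrate + reagent ⇌ idle substrate-reagent adduct, settled at all times (3.200 /M)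

The west share turns back into a clock of 6.18 min, shorter than the 7.70 min I carried. At the outset both orders stand at 0.83 rather than 1.0 because substrate and reagent bind into the idle substrate-reagent adduct. The north run shows this on the clock, with 14.0 min from the 4.68 min at which a quarter of its charge had turned, against 8.54 min from 2.85 min in the east run, a ratio of 1.64 where the rule, going by the charges, asks for 2.00.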